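**Strategy**

The N-methylpiperidine is traced back to a pyridine, and the pyridine to a 1,2,4-triazine. Piperidine atoms C3–C2(aryl)–N1–C6 are carried as the C6=C5(aryl)–N4=C3 azadiene of a 5-aryl-1,2,4-triazine, and the unsubstituted C4–C5 edge comes from norbornadiene as an acetylene equivalent. One inverse-electron-demand Diels–Alder/double cycloreversion forms C3–C4 and C5–C6 and releases N2 and cyclopentadiene. The precursor is a triazinyl phloroglucinol dimethyl ether with a mirror plane, so the later chromone annulation can only place the heterocycle at C6 of ring A. The flat pyridine masks the epimerisable benzylic amine centre until the penultimate step.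

Key step: step 3

Remark on the chemistry: 1, 4 and 14 are taken as purchasable; the sense of induction in step 8 is assigned by analogy with simpler chromones, and the antipodal ligand is used if the opposite sense is found.

**Route**

Step 1
Reactants: 1 1-(4-hydroxy-2,6-dimethoxyphenyl)ethan-1-one
Product: 2 2-(4-hydroxy-2,6-dimethoxyphenyl)-2-oxoacetaldehyde
Conditions: SeO2 (1.5 equiv), 1,4-dioxane/H2O (30:1), 100 °C; filtration from Se; azeotropic drying with toluene
Reagents that add atoms: selenium dioxide O=[Se]=O
Why: Riley oxidation of the only enolisable position, the acetyl CH3, should give the aryl glyoxal (usable as its hydrate if that forms); no stereocentre is involved.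

Step 2
Reactants: 2 2-(4-hydroxy-2,6-dimethoxyphenyl)-2-oxoacetaldehyde
Product: 3 3,5-dimethoxy-4-(1,2,4-triazin-5-yl)phenol
Conditions: formamidine acetate (3 equiv), N2H4·H2O (3 equiv), MeOH, 0 °C, 20 min; then 2, 0 °C to rt; then AcOH, 60 °C
Reagents that add atoms: formamidine acetate NC=N.CC(=O)O; hydrazine hydrate NN.O
Why: the classical 1,2,4-triazine synthesis by condensation of a 1,2-dicarbonyl compound with formamidrazone made in situ should place the aryl group at C5, because the hydrazine nitrogen condenses first with the aldehyde and the amidine nitrogen then closes onto the ketone.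

Step 3
Reactants: 3 3,5-dimethoxy-4-(1,2,4-triazin-5-yl)phenol; 4 bicyclo[2.2.1]hepta-2,5-diene (norbornadiene)
Product: 7 3,5-dimethoxy-4-(pyridin-2-yl)phenol, via triazine–norbornadiene cycloadduct 5 (not isolated), via norbornene-fused dihydropyridine 6 (not isolated)
Conditions: 4 (10 equiv), 1,2-dichlorobenzene, 150 °C, sealed tube, 24 h
Reagents that add atoms: none
Why: The triazine is an electron-poor 2-azadiene (C6=C5–N4=C3) and should add through its ring carbons C6 and C3 to one strained C=C bond of 4 in an inverse-electron-demand Diels–Alder reaction, which forms in a single concerted step the two bonds that become piperidine C3–C4 and C5–C6. Adduct 5 should lose N2 by cycloreversion to 6, and 6 should expel cyclopentadiene in a second retro-Diels–Alder step, so that 4 acts as an acetylene equivalent and C4 and C5 stay unsubstituted. The closest known reaction type is the triazine-to-pyridine conversion with norbornadiene or enamines. The six-membered nitrogen ring is closed by a concerted suprafacial [4+2] cycloaddition between two molecules, not by a tethered exo or endo cyclisation, and aromatisation makes it irreversible. No stereocentre survives, since the sp3 centres of 5 and 6 are erased on aromatisation, and the benzylic centre is deliberately left for step 10. The step needs regioselectivity and mono-addition: triazine C3 and C6 are the only carbon termini of the azadiene, the dienophile is symmetrical, the electron-rich phenol ring is inert to the electron-poor diene, and the second C=C bond of 4 leaves as cyclopentadiene.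

Step 4
Reactants: 7 3,5-dimethoxy-4-(pyridin-2-yl)phenol
Product: 9 1-[6-hydroxy-2,4-dimethoxy-3-(pyridin-2-yl)phenyl]ethan-1-one, via aryl acetate 8 (not isolated)
Conditions: Ac2O (1.5 equiv), BF3·OEt2 (4 equiv), 80 °C, 4 h; then H2O, 60 °C
Reagents that add atoms: acetic anhydride CC(=O)OC(C)=O
Why: O-acetylation followed by BF3-promoted Fries rearrangement should deliver the acetyl group ortho to the phenol, and since the para position is blocked and the two ortho positions are equivalent by symmetry only one regioisomer is expected.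

Step 5
Reactants: 9 1-[6-hydroxy-2,4-dimethoxy-3-(pyridin-2-yl)phenyl]ethan-1-one
Product: 11 5,7-dimethoxy-6-(pyridin-2-yl)-4H-chromen-4-one, via enaminone 10 (not isolated)
Conditions: Me2NCH(OMe)2 (3 equiv), toluene, 100 °C; evaporation; then AcOH, 100 °C
Reagents that add atoms: N,N-dimethylformamide dimethyl acetal COC(OC)N(C)C
Why: enaminone formation at the acetyl methyl group and acid-mediated addition–elimination of the phenol oxygen (6-endo-trig closure with loss of Me2NH) is the standard chromone annulation, and because the ring oxygen is the former para-phenol oxygen the pyridyl group is fixed at C6.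

Step 6
Reactants: 11 5,7-dimethoxy-6-(pyridin-2-yl)-4H-chromen-4-one
Product: 12 5,7-dihydroxy-6-(pyridin-2-yl)-4H-chromen-4-one
Conditions: BBr3 (6 equiv), CH2Cl2, −78 °C to rt, 16 h; then MeOH, H2O
Reagents that add atoms: none
Why: Lewis acid cleavage of the two aryl methyl ethers is placed at this robust, achiral chromone stage so that no stereocentre is ever exposed to BBr3.

Step 7
Reactants: 12 5,7-dihydroxy-6-(pyridin-2-yl)-4H-chromen-4-one
Product: 13 5,7-bis(benzyloxy)-6-(pyridin-2-yl)-4H-chromen-4-one
Conditions: BnBr (2.3 equiv), K2CO3 (4 equiv), DMF, 60 °C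
Reagents that add atoms: benzyl bromide BrCc1ccccc1
Why: Williamson etherification of both phenoxides (the chelated 5-OH needs the warm DMF conditions) should outrun quaternisation of the shielded pyridine nitrogen and installs groups that can be removed at the end without acid or base.

Step 8
Reactants: 13 5,7-bis(benzyloxy)-6-(pyridin-2-yl)-4H-chromen-4-one; 14 [4-(benzyloxy)phenyl]boronic acid
Product: 15 (2S)-5,7-bis(benzyloxy)-2-[4-(benzyloxy)phenyl]-6-(pyridin-2-yl)-2,3-dihydro-4H-chromen-4-one
Conditions: 14 (2 equiv), Pd(OCOCF3)2 (10 mol%), (R)-4-tert-butyl-2-(pyridin-2-yl)-4,5-dihydrooxazole (12 mol%), NH4PF6 (30 mol%), H2O (5 equiv), ClCH2CH2Cl, 60 °C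
Reagents that add atoms: none
Why: in this palladium-catalysed asymmetric conjugate addition of an arylboronic acid to a chromone, flavanone C2 should be set by face-selective insertion of the C2=C3 bond into the cationic aryl–palladium pyridine-oxazoline complex (catalyst control, 2S expected from the R ligand), and the base-free medium avoids retro-oxa-Michael racemisation.

Step 9
Reactants: 15 (2S)-5,7-bis(benzyloxy)-2-[4-(benzyloxy)phenyl]-6-(pyridin-2-yl)-2,3-dihydro-4H-chromen-4-one
Product: 16 2-{(2S)-5,7-bis(benzyloxy)-2-[4-(benzyloxy)phenyl]-4-oxo-3,4-dihydro-2H-chromen-6-yl}-1-methylpyridin-1-ium iodide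
Conditions: MeI (10 equiv), MeCN, 70 °C, sealed tube
Reagents that add atoms: iodomethane CI
Why: Menshutkin quaternisation at the only nucleophilic site, the pyridine nitrogen, installs the N-methyl group and activates the ring for hydrogenation, while the neutral conditions leave flavanone C2 untouched.

Step 10
Reactants: 16 2-{(2S)-5,7-bis(benzyloxy)-2-[4-(benzyloxy)phenyl]-4-oxo-3,4-dihydro-2H-chromen-6-yl}-1-methylpyridin-1-ium iodide
Product: 17 (2S)-5,7-bis(benzyloxy)-2-[4-(benzyloxy)phenyl]-6-[(2R)-1-methylpiperidin-2-yl]-2,3-dihydro-4H-chromen-4-one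
Conditions: [Ir(cod)Cl]2 (2 mol%), SynPhos (4.4 mol%, used as whichever enantiomer delivers the 2R piperidine), H2 (50 bar), toluene/CH2Cl2 (1:1), 30 °C; then aq NaHCO3
Reagents that add atoms: none
Why: iridium-catalysed asymmetric hydrogenation of a 2-aryl-N-alkylpyridinium salt should reduce the ring fully and set piperidine C2 (2R) in the final hydride transfer to C2 under control of the chiral bisphosphine, while the ketone, the benzyl ethers and the remote flavanone centre are not touched.

Step 11
Reactants: 17 (2S)-5,7-bis(benzyloxy)-2-[4-(benzyloxy)phenyl]-6-[(2R)-1-methylpiperidin-2-yl]-2,3-dihydro-4H-chromen-4-one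
Product: 18 (2S)-5,7-dihydroxy-2-(4-hydroxyphenyl)-6-[(2R)-1-methylpiperidin-2-yl]-2,3-dihydro-4H-chromen-4-one
Conditions: H2 (1 atm), 10% Pd/C, EtOAc/MeOH (1:1), rt; stopped at full conversion
Reagents that add atoms: none
Why: hydrogenolysis of the three benzyl aryl ethers under neutral conditions at room temperature should release the phenols without epimerising either stereocentre, O-benzyl cleavage being much faster than cleavage of the benzylic C–N or C2–O1 bonds.

**Compound list**

1 | 1-(4-hydroxy-2,6-dimethoxyphenyl)ethan-1-one | CC(=O)c1c(OC)cc(O)cc1OC | starting material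
2 | 2-(4-hydroxy-2,6-dimethoxyphenyl)-2-oxoacetaldehyde | O=CC(=O)c1c(OC)cc(O)cc1OC | intermediate
3 | 3,5-dimethoxy-4-(1,2,4-triazin-5-yl)phenol | COc1cc(O)cc(OC)c1-c1cnncn1 | intermediate
4 | bicyclo[2.2.1]hepta-2,5-diene (norbornadiene) | C1=CC2C=CC1C2 | starting material
5 | [4+2] adduct of 3 (through triazine C3 and C6) with one C=C of 4: a 2,3,5-triazabicyclo[2.2.2]octa-2,5-diene fused to norbornene, aryl on the imine carbon; racemic, relative configuration not specified | C12N=NC(C(c3c(OC)cc(O)cc3OC)=N1)C1C3C=CC(C3)C21 | intermediate (not isolated)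
6 | 4-(4a,5,8,8a-tetrahydro-5,8-methanoisoquinolin-3-yl)-3,5-dimethoxyphenol; racemic, relative configuration not specified | N1=CC2C3C=CC(C3)C2C=C1c1c(OC)cc(O)cc1OC | intermediate (not isolated)
7 | 3,5-dimethoxy-4-(pyridin-2-yl)phenol | COc1cc(O)cc(OC)c1-c1ccccn1 | intermediate
8 | 3,5-dimethoxy-4-(pyridin-2-yl)phenyl acetate | COc1cc(OC(C)=O)cc(OC)c1-c1ccccn1 | intermediate (not isolated)
9 | 1-[6-hydroxy-2,4-dimethoxy-3-(pyridin-2-yl)phenyl]ethan-1-one | CC(=O)c1c(O)cc(OC)c(-c2ccccn2)c1OC | intermediate
10 | (2E)-3-(dimethylamino)-1-[6-hydroxy-2,4-dimethoxy-3-(pyridin-2-yl)phenyl]prop-2-en-1-one | CN(C)/C=C/C(=O)c1c(O)cc(OC)c(-c2ccccn2)c1OC | intermediate (not isolated)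
11 | 5,7-dimethoxy-6-(pyridin-2-yl)-4H-chromen-4-one | COc1cc2occc(=O)c2c(OC)c1-c1ccccn1 | intermediate
12 | 5,7-dihydroxy-6-(pyridin-2-yl)-4H-chromen-4-one | Oc1cc2occc(=O)c2c(O)c1-c1ccccn1 | intermediate
13 | 5,7-bis(benzyloxy)-6-(pyridin-2-yl)-4H-chromen-4-one | O=c1ccoc2cc(OCc3ccccc3)c(-c3ccccn3)c(OCc3ccccc3)c12 | intermediate
14 | [4-(benzyloxy)phenyl]boronic acid | OB(O)c1ccc(OCc2ccccc2)cc1 | starting material
15 | (2S)-5,7-bis(benzyloxy)-2-[4-(benzyloxy)phenyl]-6-(pyridin-2-yl)-2,3-dihydro-4H-chromen-4-one | O=C1C[C@@H](c2ccc(OCc3ccccc3)cc2)Oc2cc(OCc3ccccc3)c(-c3ccccn3)c(OCc3ccccc3)c21 | intermediate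
16 | 2-{(2S)-5,7-bis(benzyloxy)-2-[4-(benzyloxy)phenyl]-4-oxo-3,4-dihydro-2H-chromen-6-yl}-1-methylpyridin-1-ium iodide | C[n+]1ccccc1-c1c(OCc2ccccc2)cc2c(c1OCc1ccccc1)C(=O)C[C@@H](c1ccc(OCc3ccccc3)cc1)O2.[I-] | intermediate
17 | (2S)-5,7-bis(benzyloxy)-2-[4-(benzyloxy)phenyl]-6-[(2R)-1-methylpiperidin-2-yl]-2,3-dihydro-4H-chromen-4-one | CN1CCCC[C@@H]1c1c(OCc2ccccc2)cc2c(c1OCc1ccccc1)C(=O)C[C@@H](c1ccc(OCc3ccccc3)cc1)O2 | intermediate
18 | (2S)-5,7-dihydroxy-2-(4-hydroxyphenyl)-6-[(2R)-1-methylpiperidin-2-yl]-2,3-dihydro-4H-chromen-4-one | CN1CCCC[C@@H]1c1c(O)cc2c(c1O)C(=O)C[C@@H](c1ccc(O)cc1)O2 | target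

**Step count and risks**

Total step count: 11. Longest linear sequence: 11 steps (from 1; 4 and 14 enter as purchased reactants).

The three steps most likely to fail:

Step 10. Hydride delivery to C2 of the partly reduced ring is shielded by the two ortho benzyloxy groups, and the aryl–pyridinium bond rotates slowly. The catalyst may therefore discriminate the two faces poorly, or the reduction may stall before the ring is saturated. The fallback sets out from 16 and comes back at 17. Compound 16 is reduced without stereocontrol at the new centre by rhodium-catalysed transfer hydrogenation ([Cp*RhCl2]2, KI, HCO2H/Et3N, 40 °C; aq NaHCO3). This should give 17 together with its piperidine C2 epimer (2S)-5,7-bis(benzyloxy)-2-[4-(benzyloxy)phenyl]-6-[(2S)-1-methylpiperidin-2-yl]-2,3-dihydro-4H-chromen-4-one F1. Because flavanone C2 is already fixed, the two are diastereomers and should be separable by chromatography or by fractional crystallisation of their di-p-toluoyl-L-tartrate salts; 17 then enters step 11.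

Step 8. The electron-rich 5,7-dialkoxychromone may insert slowly into the aryl–palladium bond and the pyridine nitrogen may hold back palladium, so that protodeboronation of 14 outruns addition; enantioselectivity may also erode. The fallback sets out from 13 and comes back at 15. Addition of 14 without stereocontrol ([Rh(cod)OH]2, dioxane/H2O, 60 °C) should give rac-5,7-bis(benzyloxy)-2-[4-(benzyloxy)phenyl]-6-(pyridin-2-yl)-2,3-dihydro-4H-chromen-4-one F2. Kinetic resolution by asymmetric transfer hydrogenation follows (RuCl(p-cymene)[(R,R)-TsDPEN] or its antipode, whichever consumes the 2R enantiomer; HCO2H/Et3N, EtOAc, rt, stopped just past half conversion). It should reduce the 2R enantiomer to the cis alcohol (2R,4R)-5,7-bis(benzyloxy)-2-[4-(benzyloxy)phenyl]-6-(pyridin-2-yl)-3,4-dihydro-2H-chromen-4-ol F3 and leave 15, which is separated by chromatography.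

Step 2. Ring closure of the open-chain amidrazone onto the ketone carbonyl, which is twisted and flanked by two methoxy groups, may stall, and free hydrazine may over-condense with the aldehyde. The fallback sets out from 2 and comes back at 3. Compound 2 is first condensed with formic hydrazide (EtOH, rt) to the aldehyde-derived N'-[(1E)-2-(4-hydroxy-2,6-dimethoxyphenyl)-2-oxoethylidene]formohydrazide F4. Heating F4 with NH4OAc in AcOH (110 °C, sealed tube) then lets ammonia, the smallest nitrogen nucleophile, condense with the hindered ketone and close onto the formyl carbon to give 3.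

Further compounds

F1 | step 10 | (2S)-5,7-bis(benzyloxy)-2-[4-(benzyloxy)phenyl]-6-[(2S)-1-methylpiperidin-2-yl]-2,3-dihydro-4H-chromen-4-one | CN1CCCC[C@H]1c1c(OCc2ccccc2)cc2c(c1OCc1ccccc1)C(=O)C[C@@H](c1ccc(OCc3ccccc3)cc1)O2
F2 | step 8 | rac-5,7-bis(benzyloxy)-2-[4-(benzyloxy)phenyl]-6-(pyridin-2-yl)-2,3-dihydro-4H-chromen-4-one | O=C1CC(c2ccc(OCc3ccccc3)cc2)Oc2cc(OCc3ccccc3)c(-c3ccccn3)c(OCc3ccccc3)c21
F3 | step 8 | (2R,4R)-5,7-bis(benzyloxy)-2-[4-(benzyloxy)phenyl]-6-(pyridin-2-yl)-3,4-dihydro-2H-chromen-4-ol | O[C@@H]1C[C@H](c2ccc(OCc3ccccc3)cc2)Oc2cc(OCc3ccccc3)c(-c3ccccn3)c(OCc3ccccc3)c21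
F4 | step 2 | N'-[(1E)-2-(4-hydroxy-2,6-dimethoxyphenyl)-2-oxoethylidene]formohydrazide | O=CN/N=C/C(=O)c1c(OC)cc(O)cc1OC
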